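**Retrosynthetic overview**
1. No ring is built: both carbocycles are the benzene ring of 2,4,6-trihydroxyacetophenone 1, dearomatised by four C-methylations (2) and freed of its acetyl group (syncarpic acid 3); the two rings are joined last.
2. Polarity switch: half of 3 is oxidised at C-2, through hydrate 4, to tetraone 5, in which the donor (enol) carbon of 3 has become an enolonium-type acceptor carbon.
3. Key disconnection: the exocyclic C-2=CH bond, cut to 5 and phosphonium salt 6 (used as ylide 7), two carbons that are both donors in ordinary enol and ylide chemistry; this gives alkylidene trione 8.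
4. Last disconnection: the second ring–CH bond, cut to 8 and 3 (Michael addition in the same flask), which gives watsonianone A 9.

Assumption: the target has no stereocentre (the bridging CH carries two constitutionally identical rings), so there is no enantiomer to select and the one achiral compound of the SMILES is made.

**Step 1**
Reactants: 1 2,4,6-trihydroxyacetophenone (phloroacetophenone)
Product: 2 acetylsyncarpic acid (2-acetyl-3-hydroxy-4,4,6,6-tetramethylcyclohex-2-ene-1,5-dione)
Conditions: NaOMe (6 equiv), MeI (excess), MeOH, 0 °C → reflux; aq. HCl work-up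
Reagents that add atoms: iodomethane, CI
Why: Dearomatising exhaustive C-methylation of the phloroglucinol polyanion (soft C-alkylation with MeI in MeOH) puts two methyl groups on each of C-3 and C-5, while the acetyl-bearing carbon stays as the stabilised, poorly nucleophilic β-triketone enolate; no stereocentre arises.

**Step 2**
Reactants: 2 acetylsyncarpic acid
Product: 3 syncarpic acid (5-hydroxy-2,2,6,6-tetramethylcyclohex-4-ene-1,3-dione, the enol of 2,2,4,4-tetramethylcyclohexane-1,3,5-trione)
Conditions: 6 M aq. HCl, reflux
Reagents that add atoms: none
Why: Acid-catalysed retro-Claisen deacylation of the triacylmethane: water adds to the exocyclic acetyl carbonyl and the stabilised ring enol leaves, so only the acetyl group is lost.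

**Step 3**
Reactants: 3 syncarpic acid (about 45 % of the batch)
Product: 5 syncarpic tetraone (4,4,6,6-tetramethylcyclohexane-1,2,3,5-tetraone), via tetraone hydrate 4 (not isolated)
Conditions: SeO2 (1.2 equiv), 1,4-dioxane/H2O, reflux; filter off Se; PhMe, Dean–Stark, reflux
Reagents that add atoms: selenium dioxide, O=[Se]=O; water, O (held only in hydrate 4)
Why: Riley oxidation: the enol of 3 attacks SeO2 at C-2, the only enolisable CH in the molecule (C-4 and C-6 are quaternary), and the selenium ester collapses to the C-2 ketone, first held as hydrate 4 and freed by azeotropic removal of water, the same reaction type that turns indane-1,3-dione into ninhydrin.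

**Step 4**
Reactants: 5 syncarpic tetraone; 6 (3-methylbutyl)triphenylphosphonium bromide; 3 syncarpic acid (1.1 equiv)
Product: 9 watsonianone A, via phosphorus ylide 7 (not isolated), via alkylidene trione 8 (not isolated)
Conditions: 6 (1.05 equiv), n-BuLi (1.0 equiv), THF, 0 °C; add to 5, THF, −78 → 0 °C; then 3, Et3N (20 mol %), rt; 1 M HCl work-up
Reagents that add atoms: none
Why: Wittig olefination followed by Michael addition: C-2 of 5, normally the donor carbon of syncarpic acid, is here an enolonium-type acceptor (the central, unhindered, non-enolisable and most electrophilic C=O of a vicinal tricarbonyl) that is attacked by the ylide carbon of 7 to give the doubly activated alkene 8, whose CH terminus is then attacked by the enolate of 3; the alkene has two identical flanks and the new CH carries two identical rings, so no stereochemistry has to be controlled.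

**Compound list**
1 | 2,4,6-trihydroxyacetophenone | CC(=O)c1c(O)cc(O)cc1O | starting material
2 | acetylsyncarpic acid (2-acetyl-3-hydroxy-4,4,6,6-tetramethylcyclohex-2-ene-1,5-dione) | CC(=O)C1=C(O)C(C)(C)C(=O)C(C)(C)C1=O | intermediate
3 | syncarpic acid (5-hydroxy-2,2,6,6-tetramethylcyclohex-4-ene-1,3-dione) | CC1(C)C(=O)C=C(O)C(C)(C)C1=O | intermediate
4 | tetraone hydrate (2,2-dihydroxy-4,4,6,6-tetramethylcyclohexane-1,3,5-trione) | CC1(C)C(=O)C(C)(C)C(=O)C(O)(O)C1=O | intermediate
5 | syncarpic tetraone (4,4,6,6-tetramethylcyclohexane-1,2,3,5-tetraone) | CC1(C)C(=O)C(C)(C)C(=O)C(=O)C1=O | intermediate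
6 | (3-methylbutyl)triphenylphosphonium bromide | CC(C)CC[P+](c1ccccc1)(c1ccccc1)c1ccccc1.[Br-] | starting material
7 | phosphorus ylide ((3-methylbutylidene)triphenylphosphorane) | CC(C)CC=P(c1ccccc1)(c1ccccc1)c1ccccc1 | intermediate
8 | alkylidene trione (2,2,4,4-tetramethyl-6-(3-methylbutylidene)cyclohexane-1,3,5-trione) | CC(C)CC=C1C(=O)C(C)(C)C(=O)C(C)(C)C1=O | intermediate
9 | watsonianone A (2,2'-(3-methylbutane-1,1-diyl)bis(3-hydroxy-4,4,6,6-tetramethylcyclohex-2-ene-1,5-dione)), achiral | CC(C)CC(C1=C(O)C(C)(C)C(=O)C(C)(C)C1=O)C1=C(O)C(C)(C)C(=O)C(C)(C)C1=O | target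

**Step count**
Total: 4 steps. Longest linear sequence: 4 steps (1 → 2 → 3 → 5 → 9). Compound 6 is bought and 3 enters twice. If 3 is bought instead of made, steps 1 and 2 drop out and the count is 2.

**Three steps most likely to fail**

Step 4 (most likely). The non-stabilised ylide 7 may transfer an electron to the strongly electron-poor tetraone, attack a flanking carbonyl, or add to the product alkene 8. The fallback sets out from 5 and comes back to the route at 8. It separates C–C bond formation from C=C formation while keeping C-2 as the acceptor. The organocerium reagent from (3-methylbutyl)magnesium bromide and CeCl3 (THF, −78 °C) adds to the C-2 carbonyl to give the tertiary carbinol 2-hydroxy-4,4,6,6-tetramethyl-2-(3-methylbutyl)cyclohexane-1,3,5-trione F1. Syn-dehydration with Burgess reagent (PhMe, 60 °C) can only use the side-chain CH2 hydrogens, because both ring neighbours are carbonyl carbons, so it gives 8. Compound 8 is trapped in the same flask by 3 and Et3N to give 9.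

Step 3. SeO2 can bridge two enol carbons through selenium instead of oxidising, and hydrate 4 may hold its water. The fallback sets out from 3 and comes back at 5. Condensation of 3 with N,N-dimethylformamide dimethyl acetal (PhMe, 80 °C) gives the enaminone 2-[(dimethylamino)methylidene]-4,4,6,6-tetramethylcyclohexane-1,3,5-trione F2. Ozonolysis of its electron-rich C=C (O3, CH2Cl2, −78 °C; then Me2S) gives anhydrous, selenium-free 5 with loss of N,N-dimethylformamide.

Step 1. Four C-methylations in one pot can stop at the trimethyl stage or give O-methyl ethers. The fallback sets out from 1 and comes back at 2. A double Mannich reaction (aq. CH2O, Me2NH, EtOH, rt) gives 3,5-bis[(dimethylamino)methyl]-2,4,6-trihydroxyacetophenone F3. Hydrogenolysis (H2, Pd/C, MeOH, rt) gives 2,4,6-trihydroxy-3,5-dimethylacetophenone F4. Only two dearomatising methylations (NaOMe, MeI, MeOH) are then left, at the two carbons that already carry a methyl group, to reach 2.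

**Further compounds**
F1 | step 4 | 2-hydroxy-4,4,6,6-tetramethyl-2-(3-methylbutyl)cyclohexane-1,3,5-trione | CC(C)CCC1(O)C(=O)C(C)(C)C(=O)C(C)(C)C1=O
F2 | step 3 | 2-[(dimethylamino)methylidene]-4,4,6,6-tetramethylcyclohexane-1,3,5-trione | CN(C)C=C1C(=O)C(C)(C)C(=O)C(C)(C)C1=O
F3 | step 1 | 3,5-bis[(dimethylamino)methyl]-2,4,6-trihydroxyacetophenone | CC(=O)c1c(O)c(CN(C)C)c(O)c(CN(C)C)c1O
F4 | step 1 | 2,4,6-trihydroxy-3,5-dimethylacetophenone | CC(=O)c1c(O)c(C)c(O)c(C)c1O
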